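**Retrosynthetic overview**
- The all-cis stereotriad comes last, from one face-selective syn-hydrogenation of a 1-aryl-3,4-dihydronaphthalene whose only stereocentre is C3.
- The pendant aryl group is attached by aryl-metal addition and dehydration at a 1-tetralone carbonyl.
- Key disconnection: that benzylic C=O bond, made by enantioselective desymmetrising C–H oxygenation of a meso cis-2,3-bis(methoxymethyl)tetralin. This C–O bond formation is the only enantio-determining event.
- Both CH2–OMe bonds come from double O-methylation of the meso diol, itself from the meso anhydride.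
- Ring order: the dimethoxybenzene ring is bought; ring B (the saturated carbocycle) is formed by an o-quinodimethane/maleic anhydride Diels–Alder reaction; the pendant aryl ring is attached last.

Assumption: the SMILES is read as the all-cis (1S,2S,3R) isomer (aryl and both methoxymethyl groups on one face); dibromide 1 is bought as a catalogue compound; the (S,S) ligand of step 4 is taken to give the (2S,3R) ketone, otherwise its antipode is used.

**Step 1**
Reactants: 1 1,2-bis(bromomethyl)-4,5-dimethoxybenzene; 2 maleic anhydride
Product: 4 cis-(3aR,9aS)-6,7-dimethoxy-3a,4,9,9a-tetrahydronaphtho[2,3-c]furan-1,3-dione (meso), via 4,5-dimethoxy-o-quinodimethane 3 (not isolated)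
Conditions: Zn dust (2.5 equiv), 1,4-dioxane, ultrasound, 25 °C
Reagents that add atoms: none
Why: Zinc-induced 1,4-debromination gives o-quinodimethane 3, which is trapped by maleic anhydride in a suprafacial Diels–Alder reaction, so the cyclic cis dienophile fixes the cis (meso) ring fusion.

**Step 2**
Reactants: 4 cis-(3aR,9aS)-6,7-dimethoxy-3a,4,9,9a-tetrahydronaphtho[2,3-c]furan-1,3-dione
Product: 5 cis-(2R,3S)-[6,7-dimethoxy-1,2,3,4-tetrahydronaphthalene-2,3-diyl]dimethanol (meso)
Conditions: LiAlH4 (2 equiv), THF, 0 °C → reflux; H2O/aq NaOH work-up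
Reagents that add atoms: none
Why: Hydride reduction of a cyclic anhydride to the 1,4-diol is faster than enolisation, so the cis (meso) relationship is kept.

**Step 3**
Reactants: 5 cis-(2R,3S)-[6,7-dimethoxy-1,2,3,4-tetrahydronaphthalene-2,3-diyl]dimethanol
Product: 6 cis-(2R,3S)-6,7-dimethoxy-2,3-bis(methoxymethyl)-1,2,3,4-tetrahydronaphthalene (meso)
Conditions: NaH (2.5 equiv), MeI (3 equiv), THF, 0 → 23 °C
Reagents that add atoms: iodomethane, CI
Why: Williamson ether synthesis on two primary alkoxides forms both CH2–OMe bonds of the target while the molecule is still meso, and no stereocentre is touched.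

**Step 4**
Reactants: 6 cis-(2R,3S)-6,7-dimethoxy-2,3-bis(methoxymethyl)-1,2,3,4-tetrahydronaphthalene
Product: 8 (2S,3R)-6,7-dimethoxy-2,3-bis(methoxymethyl)-3,4-dihydronaphthalen-1(2H)-one, via benzylic alcohol 7 (not isolated)
Conditions: Mn(OTf)2 (3 mol %), (S,S)-TIPS-pdp [(2S,2'S)-1,1'-bis{[5-(triisopropylsilyl)pyridin-2-yl]methyl}-2,2'-bipyrrolidine] (3.3 mol %), cyclopropanecarboxylic acid (5 equiv), 50% aq H2O2 (3 equiv, syringe pump), MeCN, −40 °C
Reagents that add atoms: hydrogen peroxide, OO
Why: Proposed new method: enantiotopos-selective benzylic C–H oxygenation of a meso cis-2,3-disubstituted tetralin, in which the chiral oxomanganese carboxylate (formally pentavalent manganese) formed from Mn(OTf)2, the ligand, H2O2 and the acid abstracts the pseudoaxial benzylic hydrogen para to a methoxy group (the weakest and most hydridic C–H in 6, ahead of the ether α-C–H and tertiary C–H bonds), the bulky silyl walls of the ligand read the configuration of the neighbouring ring stereocentre and so distinguish the two mirror-related CH2 groups, hydroxyl rebound gives alcohol 7 and a fast second oxidation gives the conjugated ketone, which is deactivated toward attack at the remaining benzylic CH2 (any over-oxidation to the meso diketone removes the minor enantiomer preferentially); oxygenation next to the (S)-configured ring carbon leaves the other one as C3 (R) and thereby sets the absolute configuration of the whole target; the closest known reaction type is manganese aminopyridine/H2O2 enantioselective desymmetrising ketonisation of cyclohexane methylene groups and benzylic oxidation of spirocyclic indanes and tetralins.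

**Step 5**
Reactants: 8 (2S,3R)-6,7-dimethoxy-2,3-bis(methoxymethyl)-3,4-dihydronaphthalen-1(2H)-one; 9 4-bromo-1,2-dimethoxybenzene
Product: 13 (3R)-1-(3,4-dimethoxyphenyl)-6,7-dimethoxy-2,3-bis(methoxymethyl)-3,4-dihydronaphthalene, via 3,4-dimethoxyphenyllithium 10 (not isolated), via arylcerium dichloride 11 (not isolated), via tertiary alcohol 12 (not isolated)
Conditions: 9, n-BuLi, THF, −78 °C; anhydrous CeCl3, −78 °C; then 8, −78 → 0 °C; then 2 M aq HCl, 23 °C
Reagents that add atoms: none
Why: Bromine–lithium exchange and transmetalation give a weakly basic organocerium reagent that adds 1,2 to the enolisable β-methoxy ketone (Imamoto addition), and E1 dehydration of the doubly benzylic tertiary alcohol can only give the C1=C2 alkene, so C2 is erased, C3 (R) is untouched and no new stereocentre is set.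

**Step 6**
Reactants: 13 (3R)-1-(3,4-dimethoxyphenyl)-6,7-dimethoxy-2,3-bis(methoxymethyl)-3,4-dihydronaphthalene
Product: 14 (1S,2S,3R)-1-(3,4-dimethoxyphenyl)-6,7-dimethoxy-2,3-bis(methoxymethyl)-1,2,3,4-tetrahydronaphthalene
Conditions: H2 (4 atm), PtO2 (5 mol %), EtOAc, 23 °C
Reagents that add atoms: none
Why: Heterogeneous catalytic hydrogenation adds both hydrogens syn to the face opposite the C3 methoxymethyl group (held pseudoaxial by allylic 1,2-strain), which places the aryl group at C1 (S) and the methoxymethyl group at C2 (S) cis to each other and to the C3 substituent; platinum is chosen to limit allylic C–O hydrogenolysis.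

**Compound list**
1 | 1,2-bis(bromomethyl)-4,5-dimethoxybenzene | COc1cc(CBr)c(CBr)cc1OC | starting material
2 | maleic anhydride (furan-2,5-dione) | O=C1OC(=O)C=C1 | starting material
3 | 4,5-dimethoxy-o-quinodimethane (2,3-dimethoxy-5,6-dimethylidenecyclohexa-1,3-diene) | COC1=CC(=C)C(=C)C=C1OC | intermediate
4 | cis-(3aR,9aS)-6,7-dimethoxy-3a,4,9,9a-tetrahydronaphtho[2,3-c]furan-1,3-dione (meso) | O=C1OC(=O)[C@H]2Cc3cc(OC)c(OC)cc3C[C@@H]12 | intermediate
5 | cis-(2R,3S)-[6,7-dimethoxy-1,2,3,4-tetrahydronaphthalene-2,3-diyl]dimethanol (meso) | OC[C@@H]1Cc2cc(OC)c(OC)cc2C[C@@H]1CO | intermediate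
6 | cis-(2R,3S)-6,7-dimethoxy-2,3-bis(methoxymethyl)-1,2,3,4-tetrahydronaphthalene (meso) | COC[C@@H]1Cc2cc(OC)c(OC)cc2C[C@@H]1COC | intermediate
7 | (1S,2S,3R)-6,7-dimethoxy-2,3-bis(methoxymethyl)-1,2,3,4-tetrahydronaphthalen-1-ol (C1 epimer drawn as expected; either epimer is oxidised on) | COC[C@@H]1Cc2cc(OC)c(OC)cc2[C@@H](O)[C@@H]1COC | intermediate
8 | (2S,3R)-6,7-dimethoxy-2,3-bis(methoxymethyl)-3,4-dihydronaphthalen-1(2H)-one | COC[C@@H]1Cc2cc(OC)c(OC)cc2C(=O)[C@@H]1COC | intermediate
9 | 4-bromo-1,2-dimethoxybenzene | COc1ccc(Br)cc1OC | starting material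
10 | (3,4-dimethoxyphenyl)lithium | [Li]c1ccc(OC)c(OC)c1 | intermediate
11 | dichloro(3,4-dimethoxyphenyl)cerium | Cl[Ce](Cl)c1ccc(OC)c(OC)c1 | intermediate
12 | (1S,2S,3R)-1-(3,4-dimethoxyphenyl)-6,7-dimethoxy-2,3-bis(methoxymethyl)-1,2,3,4-tetrahydronaphthalen-1-ol (aryl trans to the C2 substituent; C1 configuration is immaterial) | COC[C@@H]1Cc2cc(OC)c(OC)cc2[C@@](O)(c2ccc(OC)c(OC)c2)[C@@H]1COC | intermediate
13 | (3R)-1-(3,4-dimethoxyphenyl)-6,7-dimethoxy-2,3-bis(methoxymethyl)-3,4-dihydronaphthalene | COC[C@@H]1Cc2cc(OC)c(OC)cc2C(c2ccc(OC)c(OC)c2)=C1COC | intermediate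
14 | (1S,2S,3R)-1-(3,4-dimethoxyphenyl)-6,7-dimethoxy-2,3-bis(methoxymethyl)-1,2,3,4-tetrahydronaphthalene | COC[C@@H]1Cc2cc(OC)c(OC)cc2[C@H](c2ccc(OC)c(OC)c2)[C@@H]1COC | target

Total step count: 6. Longest linear sequence: 6 steps (1 → 14); the aryl bromide 9 enters in the one-pot step 5.

**Steps most likely to fail**

Step 4 (the proposed new oxygenation) is the main risk. Enantiotopos discrimination may be modest, and the electron-rich arene or the ether α-C–H bonds may be oxidised in competition. Fallback with known chemistry: set out from 6 and oxidise the benzylic position without enantiocontrol with DDQ in wet dioxane/acetic acid (established for tetralins carrying a para-methoxy group). This gives 8 together with its enantiomer (2R,3S)-6,7-dimethoxy-2,3-bis(methoxymethyl)-3,4-dihydronaphthalen-1(2H)-one F1. The two are separated by preparative supercritical-fluid chromatography on an amylose tris(3,5-dimethylphenylcarbamate) phase, F1 is discarded, and the route is rejoined at 8.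

Step 6 can fail through hydrogenolysis of the allylic C–OMe bond, slow reduction of the tetrasubstituted alkene, or insufficient face selectivity. Fallback: set out from 12, isolated by quenching step 5 with aq NH4Cl instead of acid, and remove the benzylic hydroxyl by ionic reduction (Et3SiH, BF3·OEt2, CH2Cl2, −78 → −20 °C). The diaryl-stabilised C1 cation should take up hydride on the face opposite the two cis methoxymethyl groups. C2 is never planarised, so its cis relationship to C3 is inherited from 8, which must then be used without C2 epimerisation. The all-cis target is reached directly, so the route is rejoined at 14 with no alkene and no hydrogenation (no new compound: F0).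

Step 5 can fail through enolisation or β-elimination of methanol from the hindered, electron-rich β-methoxy ketone instead of 1,2-addition. Fallback: set out from 8, deprotonate with KHMDS in THF at −78 °C and trap with PhNTf2 to give the enol triflate (3R)-6,7-dimethoxy-2,3-bis(methoxymethyl)-3,4-dihydronaphthalen-1-yl trifluoromethanesulfonate F2. Suzuki–Miyaura coupling of F2 with commercial 3,4-dimethoxyphenylboronic acid (Pd(PPh3)4, K3PO4, dioxane/H2O, 80 °C) then forms the aryl–C1 bond without any carbonyl addition, and the route is rejoined at 13.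

**Further compounds**
F1 | step 4 | (2R,3S)-6,7-dimethoxy-2,3-bis(methoxymethyl)-3,4-dihydronaphthalen-1(2H)-one | COC[C@H]1Cc2cc(OC)c(OC)cc2C(=O)[C@H]1COC
F2 | step 5 | (3R)-6,7-dimethoxy-2,3-bis(methoxymethyl)-3,4-dihydronaphthalen-1-yl trifluoromethanesulfonate | COC[C@@H]1Cc2cc(OC)c(OC)cc2C(OS(=O)(=O)C(F)(F)F)=C1COC
F0 | step 6 | none | none
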